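**Plan**

- Naming: the upper flavan has rings A (benzo), C (pyran) and B (aryl); the lower epiafzelechin unit has rings D (benzo), F (pyran) and E (aryl). Retrosynthesis: remove six benzyl ethers and a temporary bromine at C5 of ring A; cut O1–C2 and C3–C4 of ring C together (retro-[4+2]); then cut the bond from C4 to C8 of ring D.
- Enabling feature: C4 is a benzylic carbon ortho to the phenolic O1 on ring A, so O1–C8a–C4a–C4 is a latent 1-oxadiene (o-quinone methide), and C2–C3 with ring B is a 4-vinylphenol.
- Forward: rings D, E and F come intact from (−)-epiafzelechin; ring A is joined to C8 of ring D by aryllithium addition to a salicylaldehyde; ring C closes last in the cycloaddition that also brings in ring B; one hydrogenolysis removes all helpers.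
- Stereochemistry: C2 and C3 of ring F are bought with (−)-epiafzelechin. The 2,4-trans relationship in ring C comes from the bromine at C5, peri to C4; the absolute sense at C4 comes from a chiral phosphoric acid.

Key step: step 8

Remark 1: (−)-epiafzelechin is taken as a purchasable natural flavan-3-ol.
Remark 2: which face of the methide carbon a given antipode of the acid leaves open cannot be derived with certainty from the ion-pair model; the one used is whichever a trial run shows to furnish the drawn configuration.

**Step 1**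
Reactants: 1 (−)-epiafzelechin, (2R,3R)-2-(4-hydroxyphenyl)chromane-3,5,7-triol
Product: 2 5,7,4'-tri-O-benzyl-(−)-epiafzelechin, (2R,3R)-5,7-bis(benzyloxy)-2-[4-(benzyloxy)phenyl]chroman-3-ol
Conditions: BnBr (3.3 equiv), K2CO3 (3.5 equiv), DMF, 0 °C → rt
Reagents that add atoms: benzyl bromide, BrCc1ccccc1
Why: Williamson etherification in which K2CO3 ionises only the three phenols and leaves the secondary 3-OH free, and the mild base at room temperature should not open ring F, so C2 and C3 keep their configuration.

**Step 2**
Reactants: 2 5,7,4'-tri-O-benzyl-(−)-epiafzelechin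
Product: 3 3,5,7,4'-tetra-O-benzyl-(−)-epiafzelechin, (2R,3R)-3,5,7-tris(benzyloxy)-2-[4-(benzyloxy)phenyl]chromane
Conditions: NaH (1.3 equiv), BnBr (1.3 equiv), n-Bu4NI (cat.), DMF, 0 °C → rt
Reagents that add atoms: benzyl bromide, BrCc1ccccc1
Why: Williamson etherification of the secondary alkoxide, safe for C2 because with all phenols capped no quinone-methide ring opening is possible.

**Step 3**
Reactants: 3 3,5,7,4'-tetra-O-benzyl-(−)-epiafzelechin
Product: 4 8-bromo-3,5,7,4'-tetra-O-benzyl-(−)-epiafzelechin, (2R,3R)-3,5,7-tris(benzyloxy)-2-[4-(benzyloxy)phenyl]-8-bromochromane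
Conditions: NBS (1.0 equiv), CH2Cl2, −78 → −20 °C
Reagents that add atoms: N-bromosuccinimide, O=C1CCC(=O)N1Br
Why: Electrophilic aromatic bromination should go to C8 of ring D, the most nucleophilic position between O7 and O1, as is general for perbenzylated flavan-3-ols, while the mono-alkoxy ring E is far less reactive.

**Step 4**
Reactants: 5 5-bromoresorcinol (5-bromobenzene-1,3-diol)
Product: 6 2-bromo-4,6-dihydroxybenzaldehyde
Conditions: POCl3 (1.2 equiv), DMF (1.5 equiv), MeCN, 0 °C → rt; then H2O, 50 °C
Reagents that add atoms: N,N-dimethylformamide, CN(C)C=O; water, O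
Why: Vilsmeier–Haack formylation should attack the position para to one hydroxyl and ortho to the other (C4 and C6 are equivalent) in preference to the doubly flanked C2, as with other 5-substituted resorcinols.

**Step 5**
Reactants: 6 2-bromo-4,6-dihydroxybenzaldehyde
Product: 7 4-(benzyloxy)-2-bromo-6-hydroxybenzaldehyde
Conditions: BnBr (1.05 equiv), NaHCO3 (1.5 equiv), MeCN, 70 °C
Reagents that add atoms: benzyl bromide, BrCc1ccccc1
Why: Williamson etherification selective for the 4-OH, which is the more acidic (para to the formyl group) and is not held in the hydrogen bond that deactivates the 6-OH next to the aldehyde.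

**Step 6**
Reactants: 8 4-(benzyloxy)benzaldehyde
Product: 9 4-(benzyloxy)styrene (1-(benzyloxy)-4-vinylbenzene)
Conditions: Ph3PCH3Br (1.2 equiv), KOtBu (1.2 equiv), THF, 0 °C → rt
Reagents that add atoms: methyltriphenylphosphonium bromide, C[P+](c1ccccc1)(c1ccccc1)c1ccccc1.[Br-]
Why: Wittig methylenation of a non-enolisable aryl aldehyde.

**Step 7**
Reactants: 4 8-bromo-3,5,7,4'-tetra-O-benzyl-(−)-epiafzelechin; 7 4-(benzyloxy)-2-bromo-6-hydroxybenzaldehyde
Product: 12 [4-(benzyloxy)-2-bromo-6-hydroxyphenyl][(2R,3R)-3,5,7-tris(benzyloxy)-2-[4-(benzyloxy)phenyl]chroman-8-yl]methanol (mixture of carbinol epimers), via 8-lithio-3,5,7,4'-tetra-O-benzylepiafzelechin 10 (not isolated), via sodium 5-(benzyloxy)-3-bromo-2-formylphenolate 11 (not isolated)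
Conditions: 4, n-BuLi (1.05 equiv), THF, −78 °C, 15 min; then 7 pre-treated with NaH (1.05 equiv, THF, 0 °C), −78 → −20 °C; then H2O; chromatography on Et3N-washed silica
Reagents that add atoms: none
Why: Bromine–lithium exchange followed by 1,2-addition of the aryllithium to the aldehyde, whose phenol is masked as its sodium phenoxide; the carbinol centre forms as a mixture of epimers that both collapse to the same sp2 methide carbon in step 8.

**Step 8**
Reactants: 12 the diarylmethanol from step 7; 9 4-(benzyloxy)styrene
Product: 14 (2S,4S)-7-(benzyloxy)-2-[4-(benzyloxy)phenyl]-5-bromo-4-[(2R,3R)-3,5,7-tris(benzyloxy)-2-[4-(benzyloxy)phenyl]chroman-8-yl]chromane (2,4-trans), via o-quinone methide 13 (not isolated)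
Conditions: 3,3'-bis(2,4,6-triisopropylphenyl)-1,1'-binaphthyl-2,2'-diyl hydrogen phosphate (10 mol %, the antipode that furnishes the (2S,4S)-adduct), 9 (3 equiv), 4 Å molecular sieves, toluene, −20 °C → rt
Reagents that add atoms: none
Why: The acid ionises the doubly benzylic carbinol of 12 to the o-quinone methide 13, held to the chiral phosphate by a hydrogen bond at O1 (in the limit an ion pair of the ring-D-stabilised benzhydryl cation), and the nucleophilic CH2 terminus of 9 adds to the methide carbon C4 while O1 closes onto the 4-benzyloxybenzylic carbon C2 in a concerted, strongly asynchronous inverse-electron-demand oxa-[4+2] cycloaddition. The closest known reaction type is the chiral phosphoric acid-catalysed [4+2] cycloaddition of o-quinone methides from o-hydroxybenzhydrols with styrenes, which gives 2,4-diarylchromans. Ring C is the only ring closed, in the intermolecular [4+2] mode (oxadiene O1=C8a–C4a=C4 plus the vinyl group), which in the stepwise limit is C3–C4 bond formation followed by 6-exo-trig capture of the C2 cation by O1. C4 is set by the face of the methide carbon that the phosphate leaves open (catalyst control, since the ring-F stereocentres are remote), and C2 is set relative to C4 by the bromine at C5: A(1,3) strain to this peri substituent turns the ring-D aryl syn to the carbonyl oxygen, so that endo approach of the styrene aryl, or equally a chair-like closure with the C2 aryl pseudo-equatorial and the C4 aryl pseudo-axial, should lead to the 2,4-trans chroman. The descriptor 4S in 14 is the same spatial arrangement as 4R in the target, because bromine raises the CIP rank of C4a. Regioselectivity (CH2 to C4, oxygen to the benzylic carbon) follows from the polarity of the partners, and chemoselectivity from the design of 12: only O1 is a free phenol (O7 of ring D is benzylated), the tetra-ortho-substituted methide is too hindered to dimerise or take up a second arene, and the weak acid should not polymerise 9.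

**Step 9**
Reactants: 14 the hexabenzyl bromo adduct from step 8
Product: 15 (2S)-4',7-dihydroxyflavan-(4β→8)-(−)-epiafzelechin, (2R,3R)-8-[(2S,4R)-7-hydroxy-2-(4-hydroxyphenyl)chroman-4-yl]-2-(4-hydroxyphenyl)chromane-3,5,7-triol
Conditions: H2 (1 atm), Pd(OH)2/C, NaHCO3 (1.5 equiv), THF/MeOH 1:1, rt
Reagents that add atoms: none
Why: Hydrogenolysis should cleave the six O-benzyl bonds and the aryl C–Br bond (hydrodehalogenation, HBr taken up by NaHCO3) while the cyclic C2–O1 ethers and all four stereocentres stay untouched, as in the deprotection of benzylated, bromine-capped oligomeric flavans; the C4 descriptor returns to R only because the bromine is gone.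

**Compound list**

1 | (−)-epiafzelechin, (2R,3R)-2-(4-hydroxyphenyl)chromane-3,5,7-triol | Oc1cc(O)c2c(c1)O[C@H](c1ccc(O)cc1)[C@H](O)C2 | starting material
2 | 5,7,4'-tri-O-benzyl-(−)-epiafzelechin | O(Cc1ccccc1)c1cc(OCc3ccccc3)c2c(c1)O[C@H](c1ccc(OCc3ccccc3)cc1)[C@H](O)C2 | intermediate
3 | 3,5,7,4'-tetra-O-benzyl-(−)-epiafzelechin | O(Cc1ccccc1)c1cc(OCc3ccccc3)c2c(c1)O[C@H](c1ccc(OCc3ccccc3)cc1)[C@H](OCc1ccccc1)C2 | intermediate
4 | 8-bromo-3,5,7,4'-tetra-O-benzyl-(−)-epiafzelechin | O(Cc1ccccc1)c1cc(OCc3ccccc3)c2c(c1Br)O[C@H](c1ccc(OCc3ccccc3)cc1)[C@H](OCc1ccccc1)C2 | intermediate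
5 | 5-bromoresorcinol | Oc1cc(O)cc(Br)c1 | starting material
6 | 2-bromo-4,6-dihydroxybenzaldehyde | O=Cc1c(O)cc(O)cc1Br | intermediate
7 | 4-(benzyloxy)-2-bromo-6-hydroxybenzaldehyde | O=Cc1c(O)cc(OCc2ccccc2)cc1Br | intermediate
8 | 4-(benzyloxy)benzaldehyde | O=Cc1ccc(OCc2ccccc2)cc1 | starting material
9 | 4-(benzyloxy)styrene | C=Cc1ccc(OCc2ccccc2)cc1 | intermediate
10 | 8-lithio-3,5,7,4'-tetra-O-benzylepiafzelechin | [Li]c1c(OCc3ccccc3)cc(OCc3ccccc3)c2c1O[C@H](c1ccc(OCc3ccccc3)cc1)[C@H](OCc1ccccc1)C2 | intermediate (not isolated)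
11 | sodium 5-(benzyloxy)-3-bromo-2-formylphenolate | [Na+].[O-]c1cc(OCc2ccccc2)cc(Br)c1C=O | intermediate (not isolated)
12 | [4-(benzyloxy)-2-bromo-6-hydroxyphenyl][(2R,3R)-3,5,7-tris(benzyloxy)-2-[4-(benzyloxy)phenyl]chroman-8-yl]methanol, both carbinol epimers | OC(c1c(O)cc(OCc2ccccc2)cc1Br)c1c(OCc3ccccc3)cc(OCc3ccccc3)c2c1O[C@H](c1ccc(OCc3ccccc3)cc1)[C@H](OCc1ccccc1)C2 | intermediate
13 | 3-(benzyloxy)-5-bromo-6-[(tetra-O-benzylepiafzelechin-8-yl)methylidene]cyclohexa-2,4-dien-1-one, ring-D aryl syn to the carbonyl oxygen (E by the CIP rules because of the bromine) | O=C1C=C(OCc2ccccc2)C=C(Br)/C1=C/c1c(OCc3ccccc3)cc(OCc3ccccc3)c2c1O[C@H](c1ccc(OCc3ccccc3)cc1)[C@H](OCc1ccccc1)C2 | intermediate (not isolated)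
14 | (2S,4S)-7-(benzyloxy)-2-[4-(benzyloxy)phenyl]-5-bromo-4-[(2R,3R)-3,5,7-tris(benzyloxy)-2-[4-(benzyloxy)phenyl]chroman-8-yl]chromane | C(c1ccccc1)Oc1ccc([C@@H]2C[C@@H](c3c(OCc5ccccc5)cc(OCc5ccccc5)c4c3O[C@H](c3ccc(OCc5ccccc5)cc3)[C@H](OCc3ccccc3)C4)c3c(Br)cc(OCc5ccccc5)cc3O2)cc1 | intermediate
15 | (2R,3R)-8-[(2S,4R)-7-hydroxy-2-(4-hydroxyphenyl)chroman-4-yl]-2-(4-hydroxyphenyl)chromane-3,5,7-triol | Oc1ccc([C@@H]2C[C@@H](c3c(O)cc(O)c4c3O[C@H](c3ccc(O)cc3)[C@H](O)C4)c3ccc(O)cc3O2)cc1 | target

**Totals**

Total step count: 9. Longest linear sequence: 6 (steps 1, 2, 3, 7, 8, 9).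

**Steps most likely to fail**

Step 8. The chiral phosphate may fail to discriminate the two faces of the methide carbon against the bulk of ring D, the trans preference may erode, or acid-induced oligomerisation of the styrene may outrun the cycloaddition. The fallback forms the C4–C8 bond last by a Friedel–Crafts reaction; it sets out from 3 and comes back to the route at 15. Purchased racemic liquiritigenin F1 would be benzylated (BnBr, K2CO3, DMF) to racemic 7,4'-bis(benzyloxy)flavan-4-one F2. Asymmetric transfer hydrogenation with kinetic resolution (RuCl(p-cymene)[(S,S)-N-(p-toluenesulfonyl)-1,2-diphenylethylenediamine], HCO2H/Et3N) should, by the usual model, reduce the (2S)-ketone fastest to the cis-(2S,4S)-7-(benzyloxy)-2-[4-(benzyloxy)phenyl]chroman-4-ol F3 and leave the (2R)-ketone behind. Ionisation of F3 with BF3·OEt2 in CH2Cl2 at low temperature in the presence of 3 should alkylate C8 of ring D anti to the C2 aryl and give the bromine-free 2,4-trans hexabenzyl ether F4. Hydrogenolysis as in step 9 then gives 15.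

Step 7. The hindered aryllithium may add only slowly to the deactivated, poorly soluble phenoxide aldehyde, so that proton transfer or halogen–lithium scrambling takes over, and the sensitive carbinol may ionise prematurely during isolation. The fallback generates the o-quinone methide under basic conditions in a three-component union; it sets out from 7 (with 4 and 9) and comes back at 14. Compound 7 would be converted with di-tert-butyl dicarbonate, i-Pr2NEt and catalytic 4-(dimethylamino)pyridine into tert-butyl 5-(benzyloxy)-3-bromo-2-formylphenyl carbonate F5. The aryllithium 10, made from 4 as in step 7, would be added at −78 °C to F5 and an excess of 9 in the presence of MgBr2·OEt2 and the mixture warmed to room temperature. Addition to the more electrophilic aldehyde, transfer of the carbonate group to the new alkoxide and loss of tert-butyl carbonate should release 13, which 9 traps in situ to give 14. Without the chiral acid, facial selectivity rests on the substrate alone, and the two trans diastereomers would be separated by chromatography.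

Step 4. Formylation may occur at the position between the two hydroxyls, or the free phenols may be O-formylated or phosphorylated by POCl3. The fallback formylates the bis-ether and then removes one benzyl group selectively; it sets out from 5 and comes back at 7, bypassing 6 and step 5. Compound 5 would be benzylated twice (BnBr, K2CO3, DMF) to 1,3-bis(benzyloxy)-5-bromobenzene F6. Vilsmeier–Haack formylation (POCl3, DMF, 80 °C) should give 2,4-bis(benzyloxy)-6-bromobenzaldehyde F7. Chelation-controlled cleavage of the benzyl ether ortho to the aldehyde with MgBr2·OEt2 (toluene/Et2O, reflux) then gives 7.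

**Further compounds**

F1 | step 8 | racemic liquiritigenin (7,4'-dihydroxyflavan-4-one, purchased) | O=C1CC(c2ccc(O)cc2)Oc2cc(O)ccc12
F2 | step 8 | racemic 7,4'-bis(benzyloxy)flavan-4-one | O=C1CC(c2ccc(OCc3ccccc3)cc2)Oc2cc(OCc3ccccc3)ccc12
F3 | step 8 | (2S,4S)-7-(benzyloxy)-2-[4-(benzyloxy)phenyl]chroman-4-ol | C(c1ccccc1)Oc1ccc([C@@H]2C[C@H](O)c3ccc(OCc4ccccc4)cc3O2)cc1
F4 | step 8 | (2S,4R)-7-(benzyloxy)-2-[4-(benzyloxy)phenyl]-4-[(2R,3R)-3,5,7-tris(benzyloxy)-2-[4-(benzyloxy)phenyl]chroman-8-yl]chromane | C(c1ccccc1)Oc1ccc([C@@H]2C[C@@H](c3c(OCc5ccccc5)cc(OCc5ccccc5)c4c3O[C@H](c3ccc(OCc5ccccc5)cc3)[C@H](OCc3ccccc3)C4)c3ccc(OCc5ccccc5)cc3O2)cc1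
F5 | step 7 | tert-butyl 5-(benzyloxy)-3-bromo-2-formylphenyl carbonate | O=Cc1c(OC(=O)OC(C)(C)C)cc(OCc2ccccc2)cc1Br
F6 | step 4 | 1,3-bis(benzyloxy)-5-bromobenzene | Brc1cc(OCc2ccccc2)cc(OCc2ccccc2)c1
F7 | step 4 | 2,4-bis(benzyloxy)-6-bromobenzaldehyde | O=Cc1c(OCc2ccccc2)cc(OCc2ccccc2)cc1Br
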